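If a reagent enters a flask from a solid, each product takes one of it, and it is used about as fast as it dissolves, its dissolved level holds steady, and the product line then measures the feed from the solid.

common to all: starting material 0.056 M

| flask | solid second substrate | enzyme | remark | time |
|---|---|---|---|---|
| blue | 0.70 equiv | 0.02 mol% | the very flask that is asked about, followed so far |  |
| violet | 0.70 equiv | 0.04 mol% | run made earlier |  |
| flask | 0.700 equiv | 0.02 mol% |  | 40 min |

- blue (time / min: product / %, starting material / %): 2.50: 2, 101; 8.00: 3, 95; 12.0: 10, 91; 20.0: 16, 85
- violet (time / min: product / %, starting material / %): 5.00: 2, 95; 15.0: 13, 88; 25.0: 24, 76; 40.0: 37, 59

(scatter of a reading: 1.5 percentage points)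

- as a solid, counted per litre of solution: solid second substrate
- the numbers in the tables scatter with a standard deviation of 1.5 percentage points
- steps thought possible: starting material + enzyme <-> starting complex; second substrate + starting complex <-> ternary complex; ternary complex -> enzyme + product; solid second substrate <-> second substrate
- at the start none of the solid second substrate is in solution

1. product at 40 min, in percent of the starting material charged
2. concentration of second substrate in solution at 4.0 min, in percent of saturation
3. the change that raises the amount of product at 40 min, in percent of the starting material charged most ("none" if none brings more than 2 percentage points) (dawn / midnight / spring / none)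
4. amount of product at 40 min, in percent of the starting material charged, after midnight

- dawn: doubling the amount of enzyme, all else as stated
- midnight: doubling the solubility of the solid second substrate, all else as stated
- spring: doubling the dissolution coefficient of the solid second substrate, all else as stated

By 20.0 min the blue flask has made 16 % product, a line from the origin of r = 0.00800 /min of the charge. The violet run, with twice the enzyme, gives 0.00925 /min over 40.0 min, which is 1.16 times the blue line. With that ratio of readings under 2, this reckoning reads dissolving as the likely rate-limiting step in blue and r as its feed of second substrate. Each product takes one second substrate, so the blue charge of 0.700 equiv divided by r is 87.5 min: the feed time τ, the time the solid lasts at this rate.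

Since 40 min is shorter than τ, the solid outlasts the asked time at this rate. From above stands the violet reading of 37 % at the same time, with more enzyme. From below stands the estimate r·t = 32.0 %, the blue line carried forward; that line lies above the blue reading of 3 % at 8.00 min, so it counts the slow start as working time. This floor is an estimate and carries twice the scatter of 1.5 percentage points.

The forecast gives 31 %, just under the floor, with second substrate at 40 % of saturation at 4.0 min, midnight as best change and 53 % after it. Its grounds differ from this reckoning: “Doubling the enzyme gives only about 1.3 times the rate, so dissolution and enzyme share control.”

The flask gives 33.2 %, inside the bracket, and second substrate at 6.51 % of saturation at 4.0 min, far under the forecast. The best change is midnight, giving 60.8 %.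

    starting material + enzyme ⇌ starting complex (K = 7.50 /M, k = 22000 /M/s)
    second substrate + starting complex ⇌ ternary complex (K = 28.0 /M, k = 2.50 × 10⁵ /M/min)
    ternary complex → enzyme + product (k = 3500 /min)
    solid second substrate ⇌ second substrate, rate k4*(cs4 - [second substrate]) while solid is left; crystals form when [second substrate] > cs4 (solubility = 23.0 mM, k = 0.0260 /min)

Through 40.0 min the solid dissolved, falling from 94.1 % of its charge at 4.00 min to 45.1 %. Meanwhile second substrate in solution stood at 10.9 % of saturation at 20.0 min, its half-life by the forward step with starting complex, 0.95 min at 19.6 min, being short against 40 min. In this flask t/τ = 45.7 %, and product stands at 47.4 % of the solid's charge. The neighbour read at 1.5 h lies past τ, so τ gives a line ending at 70.0 %; the computed flask holds 68.3 % product and 0 % solid.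

Readings and results come from a simulation for an exercise, noise included.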